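The numbers of this flask are invented.

Take the mole per litre per second as your unit, because each flask here is a contest between two such rates: making target and losing substrate to by-product.

| flask | substrate | partner | precatalyst | time | remark |
|---|---|---|---|---|---|
| violet | 0.071 M | 2.50 equiv (fed, over 2.00 min) | 15 mol% | 2.5 min | all but partner at the start; partner goes in evenly over 2.00 min, the run ends at 2.5 min |
| red | 0.071 M | 2.50 equiv | 15 mol% |  | one stirred flow tank at steady state, fed with the mixture as stated, mean residence time 2.5 min |
| blue | 0.071 M (fed, over 2.00 min) | 2.50 equiv | 15 mol% | 2.5 min | a stirred flask in which substrate is dosed at a steady rate over 2.00 min without added volume, worked up at 2.5 min |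
| amber | 0.071 M | 2.50 equiv | 15 mol% | 2.5 min | a closed flask charged with all of it at once and left for 2.5 min |

    substrate + free catalyst → catalyst intermediate A (k1 = 16 L mol⁻¹ s⁻¹)
    partner + catalyst intermediate A → catalyst intermediate B (k2 = 1.3 L mol⁻¹ s⁻¹)
    catalyst intermediate B → by-product + catalyst intermediate C (k3 = 18 s⁻¹)
    catalyst intermediate C → free catalyst + target (k4 = 4.1 s⁻¹)
    partner + precatalyst → free catalyst + spent reagent (k5 = 0.41 L mol⁻¹ s⁻¹)
    substrate + by-product → side product (k6 = 0.71 L mol⁻¹ s⁻¹)
    catalyst intermediate C + catalyst intermediate C ⇌ resting dimer (K7 = 47 L mol⁻¹, k7 = 7.0 L mol⁻¹ s⁻¹)

* the set-up with the highest amount of target at the outlet or at the end, in percent of the substrate put in ("none" if the first two lie within 2 percentage points) (violet / red / blue / amber / none)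
* amount of target at the outlet or at the end, in percent of the substrate put in, violet
* amount of target at the outlet or at the end, in percent of the substrate put in, red
* amount of target at the outlet or at the end, in percent of the substrate put in, blue
* amount of target at the outlet or at the end, in percent of the substrate put in, amber

- a species is counted by the substrate in it: one resting dimer counts as two
- for a step with 2 of a species take k times the square, and two of it per event
- the stated concentrations are those of everything mixed, before any reaction; amounts are the same in each set-up
- the feed brings no volume worth counting
- run time (violet): 2.5 min

Each turn of the cycle makes one target and one by-product, and step 6 then turns a substrate and that by-product into side product. If a share ℓ of the substrate ends as side product, the by-product left is 1−2ℓ of the charge. So I reckon each row by ℓ/(1−ℓ) = g(1−2ℓ), where g is still to be defined from amber.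

Amber: partner halves the precatalyst in about 9.52 s, shorter than the turnover time below, so I count 0.01065 M of catalyst as active. Early on, the rate constants 1.14 s⁻¹ for capture by substrate and 4.1 s⁻¹ for release both exceed 0.185 s⁻¹ for capture of partner, so step 2 is the rate-limiting step and catalyst intermediate A the resting state. At a mean partner of 0.142 M, the charge turns over in 36.1 s. Replace the curves by straight lines: substrate falls as by-product rises, so the mean of their product is 1/2 less 1/3 of the charge squared, not the 1/4 that their separate means suggest. That gives 0.303, the loss ratio g: mean rate of step 6 over mean turnover rate, as if no by-product had yet been eaten. Then ℓ, the smaller root of the quadratic that the rule makes, is 16.8% and amber gives 83.2%.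

Blue: dosing over 2.00 min is slower than the turnover time, so substrate stays low and intermediate A holds 30.1% of the catalyst, leaving about 0.007445 M free. Step 6 now competes with step 1, and by-product averages 0.5 of the charge, so g is 0.212 and blue gives 13.4% lost and 86.6%.

Violet: taking partner as fed, with nothing deducted for what step 2 has used, the charge turns over in about 83.3 s, so g is 0.700, 25.5% is lost, and violet gives 74.5%.

Red: the tank holds by-product at its full level. With partner near 0.106 M, intermediate A holds 32.1% of the catalyst, so g is 0.436. Substrate and intermediate A also leave unconverted, and red gives 71.1%. My choice is blue.

The forecast, which unlike my reckoning sets violet and amber equal, gives 77%, 73%, 84% and 77% for violet, red, blue and amber, and names blue: "Dosing substrate keeps it starved against the by-product".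

The simulation gives 75.9% for violet, 73.1% for red, 86.6% for blue and 79.3% for amber, so the best is blue. Among blue, amber and violet, blue's loss ratio 0.212 goes with 86.6%, amber's 0.303 with 79.3% and violet's 0.700 with 75.9%, in the same order. In amber at the charged concentrations, step 6 by itself halves by-product in 0.23 min, slower than step 2 by itself halves catalyst intermediate A, in 0.050 min.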